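The oxepane ring (O, C10 bearing CH3, C1H2, C2H2, C3H–OAc, C4H–CH2OH, C5H) is treated as a cyclohexene in disguise: its C10–O–C5 ether is the scar of a cleaved C5=C10 double bond and the C3 acetate that of a Baeyer–Villiger-oxidised acetyl group. An enantioselective endo Diels–Alder reaction of methyl vinyl ketone with the open-chain diene C1=C10(CH3)–C5=C4–C15H2OSi therefore forms C1–C2 and C3–C4 in one operation and sets C3 and C4. The temporary C5=C10 bond is then cut and re-joined through oxygen, and the second seven-membered ring is closed afterwards by metathesis.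

Key step: step 4

Atom labels: C1–C10 are the carbons of the ten-membered carbocycle as used above; C6 = lactone CH–O, C7 = ring-fusion CH, C8 = CH–O-methacryloyl, C9 = CH2, C11–C13 = lactone C(=CH2)–C=O, C14 = CH3 on C10, C15 = CH2OH on C4.

Remark: the stereodescriptors of the target, (3R,4R,5R,6R,7R,8R,10R), place the ring-oxygen bonds at C5 and C10 on opposite faces of the ten-membered ring (an inside–outside 11-oxabicyclo[4.4.1]undecane). The route is built for exactly this diastereomer: the oxepane is made first with C6 and C9 trans, and the second ring is closed remote from C5 and C10.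

Step 1
Reactants: 1 methacrolein; 2 ethyl (triphenylphosphoranylidene)acetate
Product: 3 ethyl (2E)-4-methylpenta-2,4-dienoate
Conditions: CH2Cl2, rt
Reagents that add atoms: none
Why: Wittig olefination with a stabilised ylide should give the E-enoate, which fixes the geometry of the later C4=C5 diene bond.

Step 2
Reactants: 3 ethyl (2E)-4-methylpenta-2,4-dienoate
Product: 4 (2E)-4-methylpenta-2,4-dien-1-ol
Conditions: i-Bu2AlH, CH2Cl2, −78 → 0 °C; aq. KNaC4H4O6
Reagents that add atoms: none
Why: 1,2-Hydride reduction of the conjugated ester gives the allylic alcohol (O15) and leaves the diene untouched.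

Step 3
Reactants: 4 (2E)-4-methylpenta-2,4-dien-1-ol
Product: 5 tert-butyl{[(2E)-4-methylpenta-2,4-dien-1-yl]oxy}diphenylsilane
Conditions: TBDPSCl, imidazole, CH2Cl2, 0 °C → rt
Reagents that add atoms: tert-butyl(chloro)diphenylsilane, CC(C)(C)[Si](Cl)(c1ccccc1)c1ccccc1
Why: Silylation of the primary alcohol gives a robust ether that should carry O15 through the acidic, oxidative and Lewis-acidic steps to the end.

Step 4
Reactants: 5 tert-butyl{[(2E)-4-methylpenta-2,4-dien-1-yl]oxy}diphenylsilane; 6 methyl vinyl ketone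
Product: 7 1-[(1R,2S)-2-{[tert-butyl(diphenyl)silyl]oxymethyl}-4-methylcyclohex-3-en-1-yl]ethan-1-one
Conditions: (S)-3,3-diphenyl-1-(o-tolyl)tetrahydro-1H,3H-pyrrolo[1,2-c][1,3,2]oxazaborole (20 mol %), Tf2NH (18 mol %), CH2Cl2, −78 → −40 °C
Reagents that add atoms: none
Why: The triflimide-activated oxazaborolidine binds the carbonyl oxygen of 6 and lowers its LUMO, so that diene 5 adds in a concerted, asynchronous, suprafacial [4+2] cycloaddition; the closest known reaction type is the chiral oxazaborolidinium-catalysed Diels–Alder reaction of acyclic dienes with α,β-unsaturated ketones. The six-membered ring C1–C2–C3–C4–C5–C10 is closed by intermolecular (4+2) annulation, both σ bonds (C1–C2 and C3–C4) forming in the same transition state. C4 follows from the E geometry of the C4=C5 bond and suprafacial addition, C3 from the endo orientation of the acetyl group (acetyl cis to CH2OSi), and the absolute sense (1R,2S) from the catalyst, which shields one face of the coordinated enone; the mirror-image catalyst is used should the sense have to be reversed. The step needs regioselectivity for the 1,2,4-pattern, which the C10 methyl ("para" director) and the C4 substituent ("ortho" director) secure together because both raise the HOMO coefficient at C1, and endo selectivity, which Lewis-acid activation secures. The C5=C10 double bond of 7 is the temporary bond that is cut in step 6.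

Step 5
Reactants: 7 Diels–Alder adduct
Product: 9 (1R,2R)-2-{[tert-butyl(diphenyl)silyl]oxymethyl}-3,4-epoxy-4-methylcyclohexyl acetate, via epoxy ketone 8 (not isolated)
Conditions: urea–H2O2, (CF3CO)2O, Na2HPO4, CH2Cl2, 0 °C → rt
Reagents that add atoms: urea–hydrogen peroxide, NC(N)=O.OO (source of both new oxygen atoms, delivered as trifluoroperacetic acid, OOC(=O)C(F)(F)F)
Why: Prilezhaev epoxidation of the trisubstituted alkene (either face, inconsequential) is followed by Baeyer–Villiger oxidation of the methyl ketone, in which the secondary carbon C3 migrates with retention so that the acetyl group becomes the C3 acetate of the target.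

Step 6
Reactants: 9 epoxy acetate
Product: 10 (2R,3R)-2-{[tert-butyl(diphenyl)silyl]oxymethyl}-1,6-dioxoheptan-3-yl acetate
Conditions: H5IO6, THF–H2O, 0 °C → rt; used crude
Reagents that add atoms: water, O
Why: Periodic acid hydrolyses the epoxide and cleaves the glycol (Malaprade cleavage), cutting the temporary C5–C10 bond to the C5 aldehyde and the C10 methyl ketone without touching C3 or C4.

Step 7
Reactants: 10 keto aldehyde; 11 allyl methoxymethyl ether
Product: 13 (5R,6S,7R,8R)-6-{[tert-butyl(diphenyl)silyl]oxymethyl}-7-hydroxy-8-(methoxymethoxy)-2-oxodec-9-en-5-yl acetate, via (Z)-γ-(methoxymethoxy)allyl-diisopinocampheylborane 12 (not isolated)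
Conditions: 11, s-BuLi, THF, −78 °C; (−)-B-methoxydiisopinocampheylborane; BF3·OEt2; then 10, −78 °C; NaBO3·4H2O, THF–H2O, 0 °C
Reagents that add atoms: none
Why: Reagent-controlled asymmetric γ-alkoxyallylboration through a chair Zimmerman–Traxler transition state should add to the aldehyde Si face much faster than to the methyl ketone, the Z-enol ether giving the syn C5–OH/C6–OMOM pair and the pinene-derived ligands fixing C5 and C6 as R against the weak bias of C4.

Step 8
Reactants: 13 hydroxy ketone; 14 allyltrimethylsilane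
Product: 15 (2R,5R,6R,7R)-6-{[tert-butyl(diphenyl)silyl]oxymethyl}-7-[(1R)-1-(methoxymethoxy)prop-2-en-1-yl]-2-methyl-2-(prop-2-en-1-yl)oxepan-5-yl acetate
Conditions: Me3SiOTf (0.3 equiv), CH2Cl2–MeCN, −78 → −40 °C
Reagents that add atoms: none
Why: Tandem hemiketalisation and Hosomi–Sakurai allylation passes through the seven-membered 2-methyloxepan-2-ylium ion, which the allylsilane should attack anti to the C5 side chain, so that at the new quaternary C10 the allyl group (C9) is trans and the methyl cis to C6.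

Step 9
Reactants: 15 diene
Product: 16 (1R,5R,6R,7R,8R)-7-{[tert-butyl(diphenyl)silyl]oxymethyl}-5-(methoxymethoxy)-1-methyl-11-oxabicyclo[4.4.1]undec-3-en-8-yl acetate
Conditions: second-generation Grubbs catalyst (H2IMes)(PCy3)Cl2Ru=CHPh (10 mol %), CH2Cl2 (0.002 M), 40 °C
Reagents that add atoms: none
Why: Ring-closing olefin metathesis of the vinyl and allyl arms forms C7=C8 with loss of ethylene, and because C5 and C10 are already fixed trans on the first oxepane and the new bond is remote from both, the only cyclic product possible is the inside–outside bicycle.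

Step 10
Reactants: 16 MOM ether
Product: 17 (1R,5R,6R,7R,8R)-7-{[tert-butyl(diphenyl)silyl]oxymethyl}-5-hydroxy-1-methyl-11-oxabicyclo[4.4.1]undec-3-en-8-yl acetate
Conditions: Me2BBr, CH2Cl2, −78 °C; aq. NaHCO3
Reagents that add atoms: none
Why: Bromodimethylborane cleaves the formaldehyde acetal selectively at low temperature, freeing O6 while the acetate, the silyl ether and the tertiary ring ether should survive.

Step 11
Reactants: 17 allylic alcohol; 18 (diethoxyphosphoryl)acetic acid
Product: 19 C6 (diethoxyphosphoryl)acetate of 17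
Conditions: DCC, DMAP (cat.), CH2Cl2, 0 °C → rt
Reagents that add atoms: none
Why: Steglich esterification attaches C12 and C11 to O6 under neutral conditions without stereochemical change.

Step 12
Reactants: 19 allylic phosphonoacetate
Product: 20 (7S,8S)-7,8-epoxide of 19
Conditions: mCPBA, NaHCO3, CH2Cl2, 0 °C → rt
Reagents that add atoms: 3-chloroperbenzoic acid, OOC(=O)c1cccc(Cl)c1
Why: Prilezhaev epoxidation of the only alkene should occur on the face anti to the bulky allylic C6 acyloxy group, which places the epoxide oxygen trans to the tethered nucleophile as the next step requires.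

Step 13
Reactants: 20 epoxy phosphonoacetate
Product: 22 (8S)-alcohol with the 6,12-lactone and C11=C13 methylene in place, via α-phosphono lactone 21 (not isolated)
Conditions: NaH, THF, 0 → 50 °C; then (CH2O)n, rt
Reagents that add atoms: formaldehyde (from paraformaldehyde), C=O
Why: The phosphonoacetate carbanion opens the epoxide at C7 by intramolecular 5-exo attack with inversion (cis-fused lactone, C8 oxygen retained), and the resulting phosphonate-stabilised lactone anion then undergoes Horner–Wadsworth–Emmons olefination with formaldehyde to give the exocyclic methylene.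

Step 14
Reactants: 22 (8S)-alcohol; 23 methacrylic acid
Product: 24 15-O-tert-butyldiphenylsilyl ether of the target
Conditions: PPh3, DIAD, toluene, 0 °C → rt
Reagents that add atoms: none
Why: Mitsunobu esterification inverts C8, converting the (8S)-alcohol left by anti epoxide opening into the (8R)-methacrylate and completing the all-cis C6/C7/C8 array.

Step 15
Reactants: 24 silyl ether
Product: 25 target CNP0602302.1
Conditions: HF·pyridine, THF–pyridine, 0 °C → rt
Reagents that add atoms: none
Why: Fluoride cleaves the Si–O bond under buffered acidic conditions that should spare the acetate, the methacrylate and the α-methylene lactone and avoid acetyl migration from O3 to O15.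

Compound list
1 | methacrolein (2-methylprop-2-enal) | C=C(C)C=O | starting material
2 | ethyl (triphenylphosphoranylidene)acetate | CCOC(=O)C=P(c1ccccc1)(c1ccccc1)c1ccccc1 | starting material
3 | ethyl (2E)-4-methylpenta-2,4-dienoate | C=C(C)/C=C/C(=O)OCC | intermediate
4 | (2E)-4-methylpenta-2,4-dien-1-ol | C=C(C)/C=C/CO | intermediate
5 | tert-butyl{[(2E)-4-methylpenta-2,4-dien-1-yl]oxy}diphenylsilane | C=C(C)/C=C/CO[Si](c1ccccc1)(c1ccccc1)C(C)(C)C | intermediate
6 | methyl vinyl ketone (but-3-en-2-one) | C=CC(C)=O | starting material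
7 | 1-[(1R,2S)-2-{[tert-butyl(diphenyl)silyl]oxymethyl}-4-methylcyclohex-3-en-1-yl]ethan-1-one | C1C[C@@H](C(C)=O)[C@@H](CO[Si](c2ccccc2)(c2ccccc2)C(C)(C)C)C=C1C | intermediate
8 | 1-[(1R,2S)-2-{[tert-butyl(diphenyl)silyl]oxymethyl}-3,4-epoxy-4-methylcyclohexyl]ethan-1-one (epoxide diastereomers) | CC12CC[C@@H](C(C)=O)[C@@H](CO[Si](c3ccccc3)(c3ccccc3)C(C)(C)C)C1O2 | intermediate (not isolated)
9 | (1R,2R)-2-{[tert-butyl(diphenyl)silyl]oxymethyl}-3,4-epoxy-4-methylcyclohexyl acetate (epoxide diastereomers) | CC12CC[C@@H](OC(C)=O)[C@@H](CO[Si](c3ccccc3)(c3ccccc3)C(C)(C)C)C1O2 | intermediate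
10 | (2R,3R)-2-{[tert-butyl(diphenyl)silyl]oxymethyl}-1,6-dioxoheptan-3-yl acetate | CC(=O)CC[C@@H](OC(C)=O)[C@@H](CO[Si](c1ccccc1)(c1ccccc1)C(C)(C)C)C=O | intermediate
11 | allyl methoxymethyl ether (3-(methoxymethoxy)prop-1-ene) | C=CCOCOC | starting material
12 | [(2Z)-3-(methoxymethoxy)prop-2-en-1-yl]diisopinocampheylborane, from (−)-B-methoxydiisopinocampheylborane | COCO/C=C\CB([C@@H]1C[C@@H]2C[C@H]([C@H]1C)C2(C)C)[C@@H]1C[C@@H]2C[C@H]([C@H]1C)C2(C)C | intermediate (not isolated)
13 | (5R,6S,7R,8R)-6-{[tert-butyl(diphenyl)silyl]oxymethyl}-7-hydroxy-8-(methoxymethoxy)-2-oxodec-9-en-5-yl acetate | CC(=O)CC[C@@H](OC(C)=O)[C@@H](CO[Si](c1ccccc1)(c1ccccc1)C(C)(C)C)[C@@H](O)[C@H](OCOC)C=C | intermediate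
14 | allyltrimethylsilane | C=CC[Si](C)(C)C | starting material
15 | (2R,5R,6R,7R)-6-{[tert-butyl(diphenyl)silyl]oxymethyl}-7-[(1R)-1-(methoxymethoxy)prop-2-en-1-yl]-2-methyl-2-(prop-2-en-1-yl)oxepan-5-yl acetate | C=CC[C@@]1(C)CC[C@@H](OC(C)=O)[C@@H](CO[Si](c2ccccc2)(c2ccccc2)C(C)(C)C)[C@@H](O1)[C@H](OCOC)C=C | intermediate
16 | (1R,5R,6R,7R,8R)-7-{[tert-butyl(diphenyl)silyl]oxymethyl}-5-(methoxymethoxy)-1-methyl-11-oxabicyclo[4.4.1]undec-3-en-8-yl acetate (inside–outside bicycle, C7=C8 alkene) | C1C[C@@]2(C)CC[C@@H](OC(C)=O)[C@@H](CO[Si](c3ccccc3)(c3ccccc3)C(C)(C)C)[C@@H](O2)[C@H](OCOC)C=1 | intermediate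
17 | (1R,5R,6R,7R,8R)-7-{[tert-butyl(diphenyl)silyl]oxymethyl}-5-hydroxy-1-methyl-11-oxabicyclo[4.4.1]undec-3-en-8-yl acetate | C1C[C@@]2(C)CC[C@@H](OC(C)=O)[C@@H](CO[Si](c3ccccc3)(c3ccccc3)C(C)(C)C)[C@@H](O2)[C@H](O)C=1 | intermediate
18 | (diethoxyphosphoryl)acetic acid | OC(=O)CP(=O)(OCC)OCC | starting material
19 | (1R,5R,6R,7R,8R)-8-acetoxy-7-{[tert-butyl(diphenyl)silyl]oxymethyl}-1-methyl-11-oxabicyclo[4.4.1]undec-3-en-5-yl (diethoxyphosphoryl)acetate | C1C[C@@]2(C)CC[C@@H](OC(C)=O)[C@@H](CO[Si](c3ccccc3)(c3ccccc3)C(C)(C)C)[C@@H](O2)[C@H](OC(=O)CP(=O)(OCC)OCC)C=1 | intermediate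
20 | (7S,8S)-7,8-epoxide of 19 (epoxide oxygen anti to the C6 ester) | O1[C@H]2C[C@@]3(C)CC[C@@H](OC(C)=O)[C@@H](CO[Si](c4ccccc4)(c4ccccc4)C(C)(C)C)[C@@H](O3)[C@H](OC(=O)CP(=O)(OCC)OCC)[C@@H]12 | intermediate
21 | (8S)-8-hydroxy-11-(diethoxyphosphoryl) 6,12-lactone, 15-O-TBDPS, 3-O-acetyl (C11 epimers) | O[C@H]1C[C@@]2(C)CC[C@@H](OC(C)=O)[C@@H](CO[Si](c3ccccc3)(c3ccccc3)C(C)(C)C)[C@@H](O2)[C@@H]2OC(=O)C(P(=O)(OCC)OCC)[C@@H]21 | intermediate (not isolated)
22 | (8S)-8-hydroxy α-methylene 6,12-lactone, 15-O-TBDPS, 3-O-acetyl (8-epi-8-O-desmethacryloyl target silyl ether) | O[C@H]1C[C@@]2(C)CC[C@@H](OC(C)=O)[C@@H](CO[Si](c3ccccc3)(c3ccccc3)C(C)(C)C)[C@@H](O2)[C@@H]2OC(=O)C(=C)[C@@H]21 | intermediate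
23 | methacrylic acid | C=C(C)C(=O)O | starting material
24 | 15-O-tert-butyldiphenylsilyl ether of the target | C=C(C)C(=O)O[C@@H]1C[C@@]2(C)CC[C@@H](OC(C)=O)[C@@H](CO[Si](c3ccccc3)(c3ccccc3)C(C)(C)C)[C@@H](O2)[C@@H]2OC(=O)C(=C)[C@@H]21 | intermediate
25 | CNP0602302.1, (3R,4R,5R,6R,7R,8R,10R) | C=C(C)C(=O)O[C@@H]1C[C@@]2(C)CC[C@@H](OC(C)=O)[C@@H](CO)[C@@H](O2)[C@@H]2OC(=O)C(=C)[C@@H]21 | target

Total step count: 15. Longest linear sequence: 15 steps (1 → 25).

Steps most likely to fail

1. Step 9 (metathesis to the inside–outside bicycle). Strain in the trans-bridged product may slow cyclisation so much that intermolecular metathesis to oligomers or catalyst decay wins. Fallback: from 15, ozonolysis of both terminal alkenes (O3, CH2Cl2–MeOH, −78 °C; PPh3) should give the dialdehyde F1. Intramolecular McMurry coupling with low-valent titanium (TiCl3(DME)1.5, Zn–Cu, DME, reflux, slow addition) should then form the same C7=C8 alkene irreversibly and rejoin the route at 16.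

2. Step 8 (allylative oxepane closure). The seven-membered oxocarbenium ion may form too slowly, so that the ketone is allylated intermolecularly or the MOM group is lost, or it may be attacked with poor facial selectivity, which would scramble the quaternary centre C10. Fallback: from 10, the aldehyde is masked chemoselectively as the dimethyl acetal F2 (CH(OMe)3, CeCl3·7H2O, MeOH). Catalyst-controlled allylation of the methyl ketone (allylboronic acid pinacol ester, CuF2·2H2O, (R,R)-i-Pr-DuPHOS, La(Oi-Pr)3, ligand antipode chosen for 10R) should set C10 in the tertiary alcohol F3 independently of any ring. PPTS (CH2Cl2, 4 Å MS) should close the cyclic methyl acetal F4. BF3·OEt2-mediated addition of tributyl[(2Z)-3-(methoxymethoxy)prop-2-en-1-yl]stannane to the derived C5 oxocarbenium ion (attack anti to the C4 substituent, syn C5–O/C6–O through an open transition state) should then rejoin the route at 15.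

3. Step 12 (epoxidation). Facial selectivity may be poor or reversed, with oxygen delivered syn to the C6 ester; that epoxide cannot be opened by the tethered carbanion. Fallback: from 19, NBS in aqueous DME should add bromine to that same, more accessible face and water anti to it at C8, giving the trans-bromohydrin F5. DBU (CH2Cl2) should then close the epoxide on the opposite face by intramolecular displacement and rejoin the route at 20.

Further compounds
F1 | step 9 | (2R,5R,6R,7R)-6-{[tert-butyl(diphenyl)silyl]oxymethyl}-7-[(1S)-1-(methoxymethoxy)-2-oxoethyl]-2-methyl-2-(2-oxoethyl)oxepan-5-yl acetate | O=CC[C@@]1(C)CC[C@@H](OC(C)=O)[C@@H](CO[Si](c2ccccc2)(c2ccccc2)C(C)(C)C)[C@@H](O1)[C@H](OCOC)C=O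
F2 | step 8 | (2R,3R)-2-{[tert-butyl(diphenyl)silyl]oxymethyl}-1,1-dimethoxy-6-oxoheptan-3-yl acetate | CC(=O)CC[C@@H](OC(C)=O)[C@@H](CO[Si](c1ccccc1)(c1ccccc1)C(C)(C)C)C(OC)OC
F3 | step 8 | (2R,3R,6R)-2-{[tert-butyl(diphenyl)silyl]oxymethyl}-6-hydroxy-1,1-dimethoxy-6-methylnon-8-en-3-yl acetate | C=CC[C@](C)(O)CC[C@@H](OC(C)=O)[C@@H](CO[Si](c1ccccc1)(c1ccccc1)C(C)(C)C)C(OC)OC
F4 | step 8 | (2R,5R,6R)-6-{[tert-butyl(diphenyl)silyl]oxymethyl}-7-methoxy-2-methyl-2-(prop-2-en-1-yl)oxepan-5-yl acetate (anomers) | C=CC[C@@]1(C)CC[C@@H](OC(C)=O)[C@@H](CO[Si](c2ccccc2)(c2ccccc2)C(C)(C)C)C(OC)O1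
F5 | step 12 | trans-bromohydrin of 19 (7-Br syn to the C6 ester, 8-OH anti) | O[C@H]1C[C@@]2(C)CC[C@@H](OC(C)=O)[C@@H](CO[Si](c3ccccc3)(c3ccccc3)C(C)(C)C)[C@@H](O2)[C@H](OC(=O)CP(=O)(OCC)OCC)[C@@H]1Br
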